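**Retrosynthetic overview**

1. The C7=C8 bond is cut by Julia–Kocienski olefination into the (S)-α-cyclogeranyl benzothiazolyl sulfone (ring plus C7) and the C30 aldehyde apo-8'-lycopenal (C8 onward), which comes from crocetin dialdehyde and a geranyl ylide (C7'=C8').
2. The sulfone comes from (S)-α-cyclogeraniol, whose C6–C7 bond is made by a Wittig–Still [2,3] shift of the tributylstannylmethyl ether of (R)-2,4,4-trimethylcyclohex-2-en-1-ol.
3. Feature: the only stereocentre, C6, is a ring CH allylic to the C4=C5 alkene of the six-membered ring and flanked by the quaternary C1. A C4–O stereocentre on the C5=C6 alkene isomer can therefore hand C7 to C6 across one ring face and leave the alkene at C4=C5.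
4. Ring order: the single six-membered ring is built first (annulation of isobutyraldehyde with ethyl vinyl ketone) and made chiral by CBS reduction; no further ring is formed.

Key step: step 4

Assumption: carotenoid numbering is used (ring C1 = gem-dimethyl carbon, C5 = methyl-bearing sp2 carbon, C6 = stereocentre, chain from C7, acyclic half primed); the target as drawn is 6S, and tributyl(iodomethyl)stannane is taken as a purchasable reagent.

**Route**

Step 1
Reactants: 1 isobutyraldehyde; 2 ethyl vinyl ketone
Product: 4 2,4,4-trimethylcyclohex-2-en-1-one, via keto aldehyde 3 (not isolated)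
Conditions: H2SO4 (cat.), toluene, 50 °C then reflux, Dean–Stark
Reagents that add atoms: none
Why: Acid-catalysed Robinson-type annulation: Michael addition of the isobutyraldehyde enol to the enone gives 3, whose ethyl-ketone methylene can only close onto the non-enolisable aldehyde by aldol condensation to the six-membered enone; no stereocentre is formed.

Step 2
Reactants: 4 2,4,4-trimethylcyclohex-2-en-1-one
Product: 5 (R)-2,4,4-trimethylcyclohex-2-en-1-ol
Conditions: (S)-1-methyl-3,3-diphenyltetrahydro-1H,3H-pyrrolo[1,2-c][1,3,2]oxazaborole (10 mol %), BH3·SMe2, THF, −20 °C, slow addition of 4; aq. work-up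
Reagents that add atoms: none
Why: Corey–Bakshi–Shibata 1,2-reduction: the methyl-substituted alkene arm acts as the large group, so the (S)-catalyst should deliver hydride to the face that gives the (R)-carbinol (same sense as acetophenone to (R)-1-phenylethanol).

Step 3
Reactants: 5 (R)-2,4,4-trimethylcyclohex-2-en-1-ol
Product: 7 tributyl({[(1R)-2,4,4-trimethylcyclohex-2-en-1-yl]oxy}methyl)stannane, via potassium alkoxide 6 (not isolated)
Conditions: KH, THF, 0 °C; then Bu3SnCH2I, 0 °C → rt
Reagents that add atoms: tributyl(iodomethyl)stannane, CCCC[Sn](CCCC)(CCCC)CI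
Why: Williamson etherification: the potassium alkoxide displaces iodide from the primary iodomethylstannane (SN2), and the carbinol C–O bond is not touched, so the (R) configuration is kept.

Step 4
Reactants: 7 tributyl({[(1R)-2,4,4-trimethylcyclohex-2-en-1-yl]oxy}methyl)stannane
Product: 10 (S)-α-cyclogeraniol, via alkoxymethyllithium 8 (not isolated), via lithium alkoxide 9 (not isolated)
Conditions: n-BuLi (1.3 equiv), THF, −78 °C → −40 °C; H2O quench
Reagents that add atoms: none
Why: Tin–lithium exchange gives the α-alkoxymethyllithium 8, which undergoes the Wittig–Still [2,3]-sigmatropic rearrangement through a five-membered envelope transition state: the carbanion carbon (future C7) bonds to C6 while the C4–O bond breaks and the alkene moves from C5=C6 to C4=C5. The closest known reaction type is this same rearrangement of cyclohex-2-enyl stannylmethyl ethers, used for 1,3-transposition with chirality transfer. No ring is closed; the existing six-membered ring only carries the cyclic transition state. The new C6 stereocentre is controlled by the C4 carbinol configuration, because the shift is suprafacial and C7 is delivered to the ring face that carried the oxygen, turning (R)-C4–O into (S)-C6–C7. The step needs the [2,3] path to beat the [1,2] shift and protonation: the low temperature and the small, unstabilised primary carbanion favour the concerted path, A(1,2) strain with the C5 methyl holds the C4–O bond pseudoaxial as overlap requires, and the new bond forms anti to the pseudoaxial C1 methyl, so the neighbouring quaternary carbon should be tolerated. The alkene is placed at the non-conjugated C4=C5 position by the mechanism and not by an equilibrium.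

Step 5
Reactants: 10 (S)-α-cyclogeraniol
Product: 11 2-({[(1S)-2,6,6-trimethylcyclohex-2-en-1-yl]methyl}sulfanyl)-1,3-benzothiazole
Conditions: 2-mercaptobenzothiazole, PPh3, DIAD, THF, 0 °C → rt
Reagents that add atoms: 2-mercaptobenzothiazole, Sc1nc2ccccc2s1
Why: Mitsunobu thioetherification: the primary alkoxyphosphonium ion is displaced at C7 by the benzothiazole-2-thiolate (SN2), and C6 is not involved.

Step 6
Reactants: 11 2-({[(1S)-2,6,6-trimethylcyclohex-2-en-1-yl]methyl}sulfanyl)-1,3-benzothiazole
Product: 13 2-({[(1S)-2,6,6-trimethylcyclohex-2-en-1-yl]methyl}sulfonyl)-1,3-benzothiazole, via sulfoxide 12 (not isolated)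
Conditions: (NH4)6Mo7O24·4H2O (cat.), 30% aq. H2O2, EtOH, 0 °C → rt
Reagents that add atoms: hydrogen peroxide, OO
Why: Molybdate-catalysed peroxide oxidation of the sulfide through the sulfoxide to the sulfone; the peroxomolybdate attacks sulfur much faster than the trisubstituted C4=C5 alkene, which should survive.

Step 7
Reactants: 14 geranyl bromide
Product: 15 [(2E)-3,7-dimethylocta-2,6-dien-1-yl]triphenylphosphonium bromide
Conditions: PPh3, toluene, rt
Reagents that add atoms: triphenylphosphine, c1ccc(cc1)P(c1ccccc1)c1ccccc1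
Why: SN2 quaternisation of the primary allylic bromide by triphenylphosphine; the 2E alkene is kept in a non-polar solvent at room temperature.

Step 8
Reactants: 15 [(2E)-3,7-dimethylocta-2,6-dien-1-yl]triphenylphosphonium bromide; 16 crocetin dialdehyde (2.5 equiv)
Product: 18 apo-8'-lycopenal, via geranylidene ylide 17 (not isolated)
Conditions: NaOMe, MeOH/CH2Cl2, 0 °C → rt, dark (15 added slowly to 16); then I2 (cat.), CH2Cl2, daylight, rt
Reagents that add atoms: none
Why: Wittig olefination of one aldehyde group, favoured by the excess of the recoverable dialdehyde; the semi-stabilised allylic ylide should give an E/Z mixture at C7'=C8', which the iodine-catalysed isomerisation equilibrates to the all-E polyenal.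

Step 9
Reactants: 13 2-({[(1S)-2,6,6-trimethylcyclohex-2-en-1-yl]methyl}sulfonyl)-1,3-benzothiazole; 18 apo-8'-lycopenal
Product: 21 (6S)-ε,ψ-carotene, via sodiated sulfone 19 (not isolated), via alkoxide adduct 20 (not isolated)
Conditions: NaN(SiMe3)2 (1.1 equiv) added to 13 + 18, THF, −78 °C → rt, Ar, dim light; H2O quench
Reagents that add atoms: none
Why: Julia–Kocienski olefination: the C7 carbanion adds to the C8 aldehyde, and the adduct collapses by Smiles transfer of the benzothiazolyl group to oxygen and loss of SO2 and benzothiazolone anion, which with a conjugated aldehyde should favour the 7E alkene; the amide base is too weak to remove the allylic C6–H, so the stereocentre should be kept.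

**Compound list**

1 | isobutyraldehyde (2-methylpropanal) | CC(C)C=O | starting material
2 | ethyl vinyl ketone (pent-1-en-3-one) | CCC(=O)C=C | starting material
3 | 2,2-dimethyl-5-oxoheptanal | CCC(=O)CCC(C)(C)C=O | intermediate
4 | 2,4,4-trimethylcyclohex-2-en-1-one | CC1=CC(C)(C)CCC1=O | intermediate
5 | (R)-2,4,4-trimethylcyclohex-2-en-1-ol | O[C@@H]1CCC(C)(C)C=C1C | intermediate
6 | potassium (R)-2,4,4-trimethylcyclohex-2-en-1-olate | [K+].[O-][C@@H]1CCC(C)(C)C=C1C | intermediate
7 | tributyl({[(1R)-2,4,4-trimethylcyclohex-2-en-1-yl]oxy}methyl)stannane | CCCC[Sn](CCCC)(CCCC)CO[C@@H]1CCC(C)(C)C=C1C | intermediate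
8 | ({[(1R)-2,4,4-trimethylcyclohex-2-en-1-yl]oxy}methyl)lithium | [Li]CO[C@@H]1CCC(C)(C)C=C1C | intermediate
9 | lithium [(1S)-2,6,6-trimethylcyclohex-2-en-1-yl]methanolate | [Li]OC[C@@H]1C(C)=CCCC1(C)C | intermediate
10 | (S)-α-cyclogeraniol, [(1S)-2,6,6-trimethylcyclohex-2-en-1-yl]methanol | OC[C@@H]1C(C)=CCCC1(C)C | intermediate
11 | 2-({[(1S)-2,6,6-trimethylcyclohex-2-en-1-yl]methyl}sulfanyl)-1,3-benzothiazole | c1ccc2sc(SC[C@@H]3C(C)=CCCC3(C)C)nc2c1 | intermediate
12 | 2-({[(1S)-2,6,6-trimethylcyclohex-2-en-1-yl]methyl}sulfinyl)-1,3-benzothiazole (sulfur configuration not defined) | O=S(C[C@@H]1C(C)=CCCC1(C)C)c1nc2ccccc2s1 | intermediate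
13 | 2-({[(1S)-2,6,6-trimethylcyclohex-2-en-1-yl]methyl}sulfonyl)-1,3-benzothiazole | O=S(=O)(C[C@@H]1C(C)=CCCC1(C)C)c1nc2ccccc2s1 | intermediate
14 | geranyl bromide, (2E)-1-bromo-3,7-dimethylocta-2,6-diene | CC(C)=CCC/C(C)=C/CBr | starting material
15 | [(2E)-3,7-dimethylocta-2,6-dien-1-yl]triphenylphosphonium bromide | CC(C)=CCC/C(C)=C/C[P+](c1ccccc1)(c1ccccc1)c1ccccc1.[Br-] | intermediate
16 | crocetin dialdehyde (all-E 8,8'-diapocarotene-8,8'-dial) | O=C/C(C)=C/C=C/C(C)=C/C=C/C=C(C)/C=C/C=C(C)/C=O | starting material
17 | [(2E)-3,7-dimethylocta-2,6-dien-1-ylidene]triphenylphosphorane | CC(C)=CCC/C(C)=C/C=P(c1ccccc1)(c1ccccc1)c1ccccc1 | intermediate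
18 | apo-8'-lycopenal, (all-E)-2,6,11,15,19,23-hexamethyltetracosa-2,4,6,8,10,12,14,16,18,22-decaenal | CC(C)=CCC/C(C)=C/C=C/C(C)=C/C=C/C(C)=C/C=C/C=C(C)/C=C/C=C(C)/C=O | intermediate
19 | sodium salt of sulfone 13 metallated at C7 | [Na+].[CH-]([C@@H]1C(C)=CCCC1(C)C)S(=O)(=O)c1nc2ccccc2s1 | intermediate
20 | sodium β-alkoxide adduct of 19 and 18 (C7 sulfonyl, C8 alkoxide, both new centres undefined, C6 S) | [Na+].[O-]C(C([C@@H]1C(C)=CCCC1(C)C)S(=O)(=O)c1nc2ccccc2s1)/C(C)=C/C=C/C(C)=C/C=C/C=C(C)/C=C/C=C(C)/C=C/C=C(C)/CCC=C(C)C | intermediate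
21 | (6S)-ε,ψ-carotene (all-E; δ-carotene skeleton, 6S) | CC(C)=CCC/C(C)=C/C=C/C(C)=C/C=C/C(C)=C/C=C/C=C(C)/C=C/C=C(C)/C=C/[C@@H]1C(C)=CCCC1(C)C | target

**Count and risks**

Total step count: 9. Longest linear sequence: 7 steps (steps 1–6, then step 9); the polyenal branch is steps 7–8.

Steps most likely to fail:

1. Step 4. The carbanion may be protonated or take the [1,2] path before it can bond to C6 beside the quaternary C1, so that little of the rearranged alcohol forms. Fallback, from 5 back to 10: alcohol 5 would be heated with N,N-dimethylformamide dimethyl acetal (xylene, 140 °C, methanol distilled off). The alkoxy(dimethylamino)carbene formed in the flask should undergo the analogous suprafacial [2,3] shift to (S)-N,N,2,6,6-pentamethylcyclohex-2-ene-1-carboxamide F1, with the same face of C6 addressed. Reduction of F1 with LiNH2BH3 (THF, 0 °C → rt) should then give 10.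

2. Step 9. Addition of the hindered C7 carbanion to the polyenal may be slow, so that base-induced decomposition of the aldehyde or a poor E/Z ratio at C7=C8 takes over. Fallback, from 10 and 18 back to 21, with reversed polarity: 10 would be oxidised with Dess–Martin periodinane (NaHCO3, CH2Cl2, 0 °C) to (S)-α-cyclocitral F2, used cold and at once. Aldehyde 18 would be reduced with NaBH4 (MeOH/THF, 0 °C) to apo-8'-lycopenol F3 and converted with PPh3·HBr (MeOH/CH2Cl2, rt) into (apo-8'-lycopenyl)triphenylphosphonium bromide F4. The ylide of F4, preformed with n-BuLi (THF, −78 °C), is delocalised and weakly basic, so it should undergo Wittig olefination with F2 without enolising it; iodine-catalysed equilibration would then give 21.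

3. Step 8. The second aldehyde group may also react, giving the symmetrical bis-olefin, and the E/Z mixture at C7'=C8' may not equilibrate cleanly. Fallback, from 16 and 15 back to 18, by desymmetrisation: 16 would be treated with one equivalent of 2,2-dimethylpropane-1,3-diol and pyridinium p-toluenesulfonate (toluene, rt) to give crocetin dialdehyde mono(5,5-dimethyl-1,3-dioxan-2-yl) acetal F5, separated from dialdehyde and bis-acetal, which are recycled. F5 would be olefinated with an excess of ylide 17 (from 15, NaOMe) to apo-8'-lycopenal neopentyl glycol acetal F6. Hydrolysis of F6 (oxalic acid, THF/H2O, rt) and iodine-catalysed isomerisation should give 18.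

**Further compounds**

F1 | step 4 | (S)-N,N,2,6,6-pentamethylcyclohex-2-ene-1-carboxamide | CN(C)C(=O)[C@@H]1C(C)=CCCC1(C)C
F2 | step 9 | (S)-α-cyclocitral, (1S)-2,6,6-trimethylcyclohex-2-ene-1-carbaldehyde | O=C[C@@H]1C(C)=CCCC1(C)C
F3 | step 9 | apo-8'-lycopenol, (all-E)-2,6,11,15,19,23-hexamethyltetracosa-2,4,6,8,10,12,14,16,18,22-decaen-1-ol | CC(C)=CCC/C(C)=C/C=C/C(C)=C/C=C/C(C)=C/C=C/C=C(C)/C=C/C=C(C)/CO
F4 | step 9 | (apo-8'-lycopenyl)triphenylphosphonium bromide | CC(C)=CCC/C(C)=C/C=C/C(C)=C/C=C/C(C)=C/C=C/C=C(C)/C=C/C=C(C)/C[P+](c1ccccc1)(c1ccccc1)c1ccccc1.[Br-]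
F5 | step 8 | crocetin dialdehyde mono(5,5-dimethyl-1,3-dioxan-2-yl) acetal | O=C/C(C)=C/C=C/C(C)=C/C=C/C=C(C)/C=C/C=C(C)/C1OCC(C)(C)CO1
F6 | step 8 | apo-8'-lycopenal 5,5-dimethyl-1,3-dioxan-2-yl acetal | CC(C)=CCC/C(C)=C/C=C/C(C)=C/C=C/C(C)=C/C=C/C=C(C)/C=C/C=C(C)/C1OCC(C)(C)CO1
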